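- A small charge of partner, 0.240 M against 0.40 M of each substrate, is shared between the two hands, so the peaks of left-handed product and right-handed product tell how far the racemate was drawn down before the partner stopped giving product.

| flask | left-handed substrate | right-handed substrate | partner | temperature | remark | time |
|---|---|---|---|---|---|---|
| delta | 0.40 M | 0.40 M | 0.12 M | 85 °C | run made earlier |  |
| theta | 0.40 M | 0.40 M | 0.18 M | 105 °C | run made earlier |  |
| alpha | 0.20 M | 0.20 M | 0.24 M | 85 °C | run made earlier |  |
| maple | 0.40 M | 0.40 M | 0.240 M | 120 °C |  | 80 min |
| oak | 0.40 M | 0.40 M | 0.240 M | 90 °C |  | 80 min |
| ash | 0.40 M | 0.40 M | 0.240 M |  | at 120 °C until 40 min, from then on at 90 °C | 80 min |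

| run | time / min | left-handed product / % | right-handed product / % |
|---|---|---|---|
| delta | 120 | 9.0 | 4.8 |
| delta | 240 | 9.5 | 5.1 |
| delta | 360 | 9.3 | 5.2 |
| delta | 480 | 9.6 | 4.8 |
| theta | 15.0 | 13.2 | 7.8 |
| theta | 50.0 | 13.2 | 7.5 |
| theta | 80.0 | 13.3 | 7.7 |
| theta | 120 | 13.4 | 7.9 |
| theta | 180 | 13.9 | 7.5 |
| alpha | 120 | 33.3 | 21.8 |
| alpha | 240 | 33.7 | 21.9 |
| alpha | 360 | 32.7 | 21.4 |
| alpha | 480 | 33.1 | 21.6 |

(readings scatter by 0.3 percentage points)

- partner is single-handed; left-handed substrate and right-handed substrate are mirror images of each other, charged as a racemate, each of them at the stated concentration
- the numbers in the tables scatter with a standard deviation of 0.3 percentage points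
- reactions considered so far: partner + left-handed substrate -> left-handed product; partner + right-handed substrate -> right-handed product; partner -> decomposed reagent
- the handed part of partner does not stay in what it makes, so the products of the two hands are mirror images too

* which flask leads in share of left-handed product in all that became left-handed product or right-handed product ("all alike" within 1.5 percentage points) (maple / oak / ash / all alike)
* share of left-handed product in all that became left-handed product or right-handed product, maple
* share of left-handed product in all that became left-handed product or right-handed product, oak
* share of left-handed product in all that became left-handed product or right-handed product, ash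

- Delta, theta and alpha show no drift standing clear of the scatter of 0.3 percentage points, and theta already reads its level at 15.0 min, so maple, hotter than theta at 120 °C, should have stopped before ash is cooled, and ash is reckoned as maple; alpha reads its level at 120 min, and oak, hotter than alpha with twice its substrate, is reckoned level by about 60.0 min, earlier than its 80 min.
- The first way uses the selectivity factor, the logarithm of the fraction of left-handed substrate left divided by that of the fraction of right-handed substrate left, which reads 1.98 in delta, 1.87 in theta and 1.92 in alpha, with a mean of 1.92.
- The readings of theta put 93.7% of its partner into product, so the new flasks are reckoned to reach 28.1% product, in percent of both substrates charged together.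
- The share at the start, the factor over itself plus one, is 65.8%; put back, it takes 37.0% of the left-handed substrate, the factor then allows 21.4% of the right-handed substrate, and the share becomes 63.4%, and one more round gives 63.5%.
- The second way does without the factor: the readings of delta average 14.3% product with a left-handed share of 65.3%, those of alpha 54.9% with 60.5%, both at 85 °C, and a straight line between them gives 63.6% at the reckoned product; both ways lean on the same readings, so this agreement tests the reckoning, not the readings, and the reckoning here commits to about 63.5% for maple, oak and ash alike.
- The forecast says all alike, with 62.4% for maple, 63.7% for oak and 62.4% for ash, and differs from the single factor used here by letting it move with temperature: “Extrapolating the weak temperature dependence gives s ≈ 1.93 at 90 °C and about 1.82 at 120 °C.”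

    partner + left-handed substrate → left-handed product (k = 0.0705 M⁻¹ s⁻¹, Ea = 63.0 kJ mol⁻¹)
    partner + right-handed substrate → right-handed product (k = 0.0371 M⁻¹ s⁻¹, Ea = 62.0 kJ mol⁻¹)
    partner → decomposed reagent (k = 0.00149 s⁻¹, Ea = 97.0 kJ mol⁻¹)
    (constants at 90 °C)

- The flasks come out all alike, with 63.8% in maple, 63.8% in ash and 63.2% in oak, a spread of 0.60 points against the margin of 1.5 points. Maple holds 0.0214 M of decomposed reagent at a conversion of 27.3%, and oak 0.00957 M at 28.8%. In maple, 80% of right-handed substrate left gives by the factor 65.2% of left-handed substrate, and 65% stands there. The neighbour of maple with 0.96 M of partner keeps 11% of right-handed substrate, so the factor gives 1.54% of left-handed substrate, and that flask holds 1.4%.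

The readings were generated by integration with made-up constants, noise included.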